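**Retrosynthetic overview**
1. Target 40 ⇒ C6 alcohol 34 + (2R,3R)-epoxy acid 38 (last step, esterification).
2. 34 ⇒ 33 ⇒ open-chain keto ester 31, which holds only the lactone ring: one flask joins C2 to C1 (Claisen acylation, 10-membered carbocycle) and the C3 oxygen to C10 (displacement of a tertiary mesylate with inversion, furanone ring).
3. Enabling feature: the 3(2H)-furanone ring O–C3=C2–C1(=O)–C10 is a cyclized 1,3-diketone. Its O–C3=C2 half is the enolate of a C3 acetyl group (nucleophilic at C2 and at O), its C1–C10 half is an acyl group with a leaving group on the α-carbon (electrophilic at C1 and C10), and the bridge C4–C9 with the (Z)-C4=C5 alkene and the trans C7–C8 lactone keeps the two halves within reach.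
4. 31 ⇒ Evans syn-aldol (C7–C8; imide 13 + aldehyde 5), vinyllithium acylation (C5–C6; iodide 9), Evans–Tishchenko reduction (C6), lactonization and α-methylenation; C10 comes from (R)-2-methylglycidol 1.
5. Ring order: γ-lactone (step 12), then carbocycle and furanone together (step 19); the oxirane of the side chain is made apart (step 22).

Key step: step 19

Remark: locants C1–C15 follow the germacrane skeleton of the target: C1 furanone C=O, C2 furanone =CH, C3 furanone C–O, C4 (methyl C15)=C5, C6 ester-bearing CH, C7, C8 lactone O–CH, C9 CH2, C10 quaternary carbon (methyl C14), C11 (=C13H2), C12 lactone C=O.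
Assumption: compounds 1, 6, 10, 11 and 35 are bought as single isomers.

Step 1
Reactants: 1 (R)-2-methylglycidol
Product: 2 (S)-2-methylpent-4-ene-1,2-diol
Conditions: CH2=CHMgBr (3 equiv), CuI (10 mol%), THF, −30 → 0 °C
Reagents that add atoms: vinylmagnesium bromide C=C[Mg]Br
Why: Copper-catalysed Grignard opening of the epoxide at its unsubstituted CH2 terminus (SN2) leaves the tertiary carbinol center C10 untouched.

Step 2
Reactants: 2 (S)-2-methylpent-4-ene-1,2-diol
Product: 3 (S)-4-allyl-2,2,4-trimethyl-1,3-dioxolane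
Conditions: Me2C(OMe)2, PPTS (cat.), CH2Cl2, 23 °C
Reagents that add atoms: 2,2-dimethoxypropane COC(C)(C)OC
Why: Acid-catalysed transketalization (acetonide formation) masks the C1 and C10 hydroxyls together.

Step 3
Reactants: 3 (S)-4-allyl-2,2,4-trimethyl-1,3-dioxolane
Product: 5 2-[(4S)-2,2,4-trimethyl-1,3-dioxolan-4-yl]acetaldehyde (fragment E), via ozonide 4 (not isolated)
Conditions: O3, CH2Cl2, −78 °C; then Me2S, −78 → 23 °C
Reagents that add atoms: ozone [O-][O+]=O
Why: Ozonolysis with reductive work-up cleaves the terminal alkene to the C8 aldehyde without touching a stereocenter.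

Step 4
Reactants: 6 (S)-but-3-yn-2-ol
Product: 8 (2S,3Z)-4-iodo-3-methylbut-3-en-2-ol, via alkenylmagnesium alkoxide 7 (not isolated)
Conditions: MeMgBr (3 equiv), CuI (10 mol%), Et2O, 0 → 23 °C; then I2, −20 °C
Reagents that add atoms: methylmagnesium bromide C[Mg]Br; iodine II
Why: Hydroxyl-directed copper-catalysed anti-carbomagnesiation of the propargylic alcohol (methyl to the internal carbon, magnesium chelated by the alkoxide) and iodinolysis with retention fix the C4=C5 geometry with C3 and iodine cis.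

Step 5
Reactants: 8 (2S,3Z)-4-iodo-3-methylbut-3-en-2-ol
Product: 9 TBS ether of 8 (fragment W)
Conditions: TBSCl, imidazole, DMF, 23 °C
Reagents that add atoms: tert-butyldimethylsilyl chloride CC(C)(C)[Si](C)(C)Cl
Why: Standard silylation of the secondary alcohol, which is the masked C3 ketone.

Step 6
Reactants: 10 mono-tert-butyl succinate; 11 (R)-4-benzyl-2-oxazolidinone
Product: 13 (4R)-4-benzyl-3-[4-(tert-butoxy)-4-oxobutanoyl]-1,3-oxazolidin-2-one, via mixed pivalic anhydride 12 (not isolated)
Conditions: t-BuCOCl, Et3N, THF, −20 °C; then 11, LiCl, −20 → 23 °C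
Reagents that add atoms: none
Why: N-acylation of the oxazolidinone through the mixed anhydride, which reacts at its less hindered carbonyl.

Step 7
Reactants: 13 imide; 5 aldehyde (fragment E)
Product: 15 syn-aldol adduct, via boron enolate 14 (not isolated)
Conditions: Bu2BOTf, i-Pr2NEt, CH2Cl2, 0 °C; then 5, −78 → 0 °C; then pH 7 buffer, MeOH, H2O2, 0 °C
Reagents that add atoms: none
Why: Evans syn-aldol reaction, in which the (Z)-boron enolate reacts through a chair Zimmerman–Traxler transition state on the face away from the benzyl group and so sets C7 and C8 (syn, the arrangement of the trans-lactone).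

Step 8
Reactants: 15 syn-aldol adduct
Product: 16 Weinreb amide
Conditions: MeONHMe·HCl, AlMe3, CH2Cl2, −10 → 0 °C
Reagents that add atoms: N,O-dimethylhydroxylamine hydrochloride CNOC.Cl
Why: Aluminium amide transamination of the β-hydroxy imide gives the Weinreb amide and releases the auxiliary.

Step 9
Reactants: 9 vinyl iodide (fragment W); 16 Weinreb amide
Product: 18 β-hydroxy (Z)-enone, via vinyllithium 17 (not isolated)
Conditions: 9, t-BuLi (2 equiv per iodide), Et2O, −78 °C; then 16 (0.45 equiv), −78 → −40 °C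
Reagents that add atoms: none
Why: Iodine–lithium exchange with retention of alkene geometry and acylation of the vinyllithium by the Weinreb amide (chelated tetrahedral intermediate, no over-addition) form the C5–C6 bond.

Step 10
Reactants: 18 β-hydroxy (Z)-enone
Product: 19 anti-1,3-diol 8-monoacetate
Conditions: SmI2 (0.3 equiv), MeCHO (8 equiv), THF, −10 °C
Reagents that add atoms: acetaldehyde CC=O
Why: Evans–Tishchenko reduction, in which the samarium-bound hemiacetal on O8 delivers hydride to C6 through a chair transition state and sets C6 anti to C8 while leaving O8 acetylated and O6 free.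

Step 11
Reactants: 19 anti-1,3-diol 8-monoacetate
Product: 20 6-O-TIPS ether
Conditions: TIPSOTf, 2,6-lutidine, CH2Cl2, −40 → 0 °C
Reagents that add atoms: triisopropylsilyl triflate CC(C)[Si](C(C)C)(C(C)C)OS(=O)(=O)C(F)(F)F
Why: Silyl triflate protection of the hindered allylic C6 hydroxyl, the only free hydroxyl.

Step 12
Reactants: 20 6-O-TIPS ether
Product: 22 trans-γ-lactone, via hydroxy ester 21 (not isolated)
Conditions: K2CO3, MeOH, 23 °C; then NaH (0.2 equiv), THF, 0 → 23 °C
Reagents that add atoms: none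
Why: Methanolysis of the acetate frees only O8, whose alkoxide lactonizes onto the tert-butyl ester (5-exo-trig), and the syn C7/C8 arrangement makes the lactone trans-disubstituted.

Step 13
Reactants: 22 trans-γ-lactone
Product: 26 α-methylene lactone, via lithium enolate 23 (not isolated), via Mannich base 24 (not isolated), via ammonium iodide 25 (not isolated)
Conditions: LiN(i-Pr)2, THF, −78 °C; CH2=NMe2+ I−, −78 → 23 °C; then MeI, MeOH, 23 °C; then NaHCO3, CH2Cl2/H2O, 23 °C
Reagents that add atoms: Eschenmoser's salt C=[N+](C)C.[I-]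
Why: Aminomethylation of the only available enolate (C11) with Eschenmoser's salt, N-methylation and Hofmann-type elimination give the exocyclic methylene.

Step 14
Reactants: 26 α-methylene lactone
Product: 27 triol
Conditions: CSA (0.2 equiv), MeOH, 0 → 23 °C
Reagents that add atoms: none
Why: Acid-catalysed methanolysis removes the acetonide and the secondary TBS ether, while the bulkier TIPS ether should survive.

Step 15
Reactants: 27 triol
Product: 28 keto aldehyde
Conditions: Dess–Martin periodinane (3 equiv), CH2Cl2, 0 → 23 °C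
Reagents that add atoms: none
Why: Dess–Martin oxidation takes the primary C1 alcohol to the aldehyde and the allylic C3 alcohol to the methyl ketone, and the tertiary C10 alcohol is inert.

Step 16
Reactants: 28 keto aldehyde
Product: 29 α-hydroxy acid
Conditions: NaClO2, NaH2PO4, 2-methylbut-2-ene, t-BuOH/H2O, 0 °C
Reagents that add atoms: sodium chlorite [Na+].[O-]Cl=O
Why: Pinnick oxidation of the non-enolizable aldehyde, with a hypochlorite scavenger that protects the alkenes.

Step 17
Reactants: 29 α-hydroxy acid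
Product: 30 pentafluorophenyl ester
Conditions: C6F5OH, EDC·HCl, CH2Cl2, 0 → 23 °C
Reagents that add atoms: pentafluorophenol Oc1c(F)c(F)c(F)c(F)c1F
Why: Carbodiimide esterification gives the activated ester, and the hindered tertiary hydroxyl should not compete with the phenol.

Step 18
Reactants: 30 pentafluorophenyl ester
Product: 31 (10S)-mesylate
Conditions: MsCl, Et3N, CH2Cl2, −20 → 0 °C
Reagents that add atoms: methanesulfonyl chloride CS(=O)(=O)Cl
Why: Sulfene-type mesylation of the tertiary α-hydroxy ester occurs at oxygen, so C10 keeps its configuration.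

Step 19
Reactants: 31 (10S)-mesylate
Product: 33 bicyclic furanone 6-O-TIPS ether, via macrocyclic diketone 32 (not isolated)
Conditions: MgBr2·OEt2 (3 equiv), i-Pr2NEt (4 equiv), CH2Cl2, 23 °C, 31 added by syringe pump (final 1 mM); then DBU (3 equiv), MeCN, 40 °C
Reagents that add atoms: none
Why: Proposed new method: MgBr2·OEt2 with i-Pr2NEt enolizes only the C3 acetyl group (soft enolization; C11 of the lactone is sp2 and carries no hydrogen), and the C2 magnesium enolate attacks the pentafluorophenyl ester carbon C1 in an intramolecular Claisen acylation (10-exo-trig at the acyl carbon) that closes the carbocycle as the chelated 1,3-diketonate 32. DBU then frees the enolate oxygen on C3, which displaces the tertiary mesylate at C10 by 5-exo-tet SN2 attack and closes the 3(2H)-furanone. The closest known reactions are the intermolecular soft-enolization acylation of ketones with pentafluorophenyl esters or N-acylbenzotriazoles, the base-mediated cyclization of γ-halo β-diketones to 3(2H)-furanones, and invertive substitution at tertiary α-sulfonyloxy carbonyl centers; new here are their fusion in one flask and the medium-ring closure. C10 is the only new stereocenter and is set by inversion of the (10S)-mesylate to (10R), because the flanking C1 carbonyl disfavors ionization and lowers the barrier to backside attack. The step needs C- over O-acylation and cyclization over oligomerization: magnesium chelation steers the enolate to C-acylation and makes the diketonate a thermodynamic sink, slow addition keeps the concentration near 1 mM, and the (Z)-C4=C5 alkene together with the trans-lactone on C7–C8 turns C2 and C1 toward each other. Oxygen attack at C10 (five-membered ring) should outrun carbon attack from C2 (three-membered ring), and the α-methylene lactone and silyl ether are inert to the amine bases.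

Step 20
Reactants: 33 bicyclic furanone 6-O-TIPS ether
Product: 34 bicyclic C6 alcohol
Conditions: HF·pyridine, pyridine, THF, 0 → 23 °C
Reagents that add atoms: none
Why: Fluoride cleavage of the silyl ether under buffered conditions that should spare the furanone and the α-methylene lactone.

Step 21
Reactants: 35 methyl angelate
Product: 36 (Z)-2-methylbut-2-en-1-ol
Conditions: i-Bu2AlH (2.2 equiv), CH2Cl2, −78 °C
Reagents that add atoms: none
Why: Low-temperature hydride reduction of the ester to the allylic alcohol keeps the (Z)-geometry.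

Step 22
Reactants: 36 (Z)-2-methylbut-2-en-1-ol
Product: 37 [(2S,3R)-2,3-dimethyloxiran-2-yl]methanol
Conditions: Ti(OiPr)4 (10 mol%), L-(+)-diethyl tartrate (12 mol%), t-BuOOH, 4 Å molecular sieves, CH2Cl2, −20 °C
Reagents that add atoms: tert-butyl hydroperoxide CC(C)(C)OO
Why: Sharpless asymmetric epoxidation, in which the L-(+)-tartrate complex selects the alkene face that gives the (2S,3R)-epoxy alcohol and the (Z)-alkene fixes CH2OH and the C3 methyl cis.

Step 23
Reactants: 37 [(2S,3R)-2,3-dimethyloxiran-2-yl]methanol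
Product: 38 (2R,3R)-2,3-dimethyloxirane-2-carboxylic acid
Conditions: RuCl3 (2 mol%), NaIO4, CCl4/MeCN/H2O, 23 °C
Reagents that add atoms: sodium periodate [Na+].[O-]I(=O)(=O)=O; water O
Why: RuO4-catalysed oxidation of the primary alcohol to the acid leaves the oxirane intact, and the C2 descriptor changes only through the priority change.

Step 24
Reactants: 38 (2R,3R)-2,3-dimethyloxirane-2-carboxylic acid; 34 bicyclic C6 alcohol
Product: 40 target CNP0258430.3, via mixed anhydride 39 (not isolated)
Conditions: 38, 2,4,6-trichlorobenzoyl chloride, Et3N, THF, 23 °C; then 34, DMAP, toluene, 23 °C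
Reagents that add atoms: none
Why: Yamaguchi esterification of the hindered allylic alcohol through the mixed anhydride with DMAP catalysis touches no stereocenter.

**Compound list**
1 | (R)-2-methylglycidol, [(2R)-2-methyloxiran-2-yl]methanol | OC[C@]1(C)CO1 | starting material
2 | (2S)-2-methylpent-4-ene-1,2-diol | C=CC[C@](C)(O)CO | intermediate
3 | (4S)-2,2,4-trimethyl-4-(prop-2-en-1-yl)-1,3-dioxolane | C=CC[C@@]1(C)COC(C)(C)O1 | intermediate
4 | ozonide of 3, 3-{[(4S)-2,2,4-trimethyl-1,3-dioxolan-4-yl]methyl}-1,2,4-trioxolane | C1OOC(C[C@@]2(C)COC(C)(C)O2)O1 | intermediate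
5 | 2-[(4S)-2,2,4-trimethyl-1,3-dioxolan-4-yl]acetaldehyde (fragment E: C8, C9, C10, C14, C1) | O=CC[C@@]1(C)COC(C)(C)O1 | intermediate
6 | (S)-but-3-yn-2-ol | C#C[C@H](C)O | starting material
7 | cyclic alkenylmagnesium alkoxide from anti-carbomagnesiation of 6 | C[C@@H]1O[Mg]C=C1C | intermediate
8 | (2S,3Z)-4-iodo-3-methylbut-3-en-2-ol | C[C@H](O)/C(C)=C\I | intermediate
9 | tert-butyl{[(2S,3Z)-4-iodo-3-methylbut-3-en-2-yl]oxy}dimethylsilane (fragment W: C2–C5, C15) | C[C@H](O[Si](C)(C)C(C)(C)C)/C(C)=C\I | intermediate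
10 | 4-(tert-butoxy)-4-oxobutanoic acid (mono-tert-butyl succinate) | CC(C)(C)OC(=O)CCC(=O)O | starting material
11 | (4R)-4-benzyl-1,3-oxazolidin-2-one | O=C1N[C@H](Cc2ccccc2)CO1 | starting material
12 | mixed anhydride of 10 with pivalic acid | CC(C)(C)OC(=O)CCC(=O)OC(=O)C(C)(C)C | intermediate
13 | (4R)-4-benzyl-3-[4-(tert-butoxy)-4-oxobutanoyl]-1,3-oxazolidin-2-one | CC(C)(C)OC(=O)CCC(=O)N1[C@H](Cc2ccccc2)COC1=O | intermediate
14 | (Z)-dibutylboron enolate of 13 | CCCCB(CCCC)O/C(=C\CC(=O)OC(C)(C)C)N1[C@H](Cc2ccccc2)COC1=O | intermediate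
15 | tert-butyl (3R,4S)-3-{[(4R)-4-benzyl-2-oxo-1,3-oxazolidin-3-yl]carbonyl}-4-hydroxy-5-[(4S)-2,2,4-trimethyl-1,3-dioxolan-4-yl]pentanoate (syn-aldol adduct; C7, C8 set) | CC(C)(C)OC(=O)C[C@H]([C@@H](O)C[C@@]1(C)COC(C)(C)O1)C(=O)N1[C@H](Cc2ccccc2)COC1=O | intermediate
16 | tert-butyl (3R,4S)-4-hydroxy-3-[methoxy(methyl)carbamoyl]-5-[(4S)-2,2,4-trimethyl-1,3-dioxolan-4-yl]pentanoate | CC(C)(C)OC(=O)C[C@H]([C@@H](O)C[C@@]1(C)COC(C)(C)O1)C(=O)N(C)OC | intermediate
17 | (1Z,3S)-3-(tert-butyldimethylsilyloxy)-2-methylbut-1-enyllithium | C[C@H](O[Si](C)(C)C(C)(C)C)/C(C)=C\[Li] | intermediate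
18 | β-hydroxy (Z)-enone: C6 ketone, C8 hydroxyl, C12 tert-butyl ester, C3 OTBS, C1/C10 acetonide | C[C@H](O[Si](C)(C)C(C)(C)C)/C(C)=C\C(=O)[C@H](CC(=O)OC(C)(C)C)[C@@H](O)C[C@@]1(C)COC(C)(C)O1 | intermediate
19 | anti-1,3-diol monoacetate: C6 hydroxyl (S), C8 acetate, otherwise as 18 | C[C@H](O[Si](C)(C)C(C)(C)C)/C(C)=C\[C@H](O)[C@H](CC(=O)OC(C)(C)C)[C@@H](OC(C)=O)C[C@@]1(C)COC(C)(C)O1 | intermediate
20 | 6-O-triisopropylsilyl ether of 19 | C[C@H](O[Si](C)(C)C(C)(C)C)/C(C)=C\[C@H](O[Si](C(C)C)(C(C)C)C(C)C)[C@H](CC(=O)OC(C)(C)C)[C@@H](OC(C)=O)C[C@@]1(C)COC(C)(C)O1 | intermediate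
21 | C8 alcohol from 20 (acetate removed, tert-butyl ester kept) | C[C@H](O[Si](C)(C)C(C)(C)C)/C(C)=C\[C@H](O[Si](C(C)C)(C(C)C)C(C)C)[C@H](CC(=O)OC(C)(C)C)[C@@H](O)C[C@@]1(C)COC(C)(C)O1 | intermediate
22 | trans-disubstituted γ-lactone (C12–O8), 6-OTIPS, 3-OTBS, C1/C10 acetonide | C[C@H](O[Si](C)(C)C(C)(C)C)/C(C)=C\[C@H](O[Si](C(C)C)(C(C)C)C(C)C)[C@@H]1CC(=O)O[C@H]1C[C@@]1(C)COC(C)(C)O1 | intermediate
23 | lithium enolate of lactone 22 | C[C@H](O[Si](C)(C)C(C)(C)C)/C(C)=C\[C@H](O[Si](C(C)C)(C(C)C)C(C)C)[C@@H]1C=C(O[Li])O[C@H]1C[C@@]1(C)COC(C)(C)O1 | intermediate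
24 | Mannich base: 11-(dimethylaminomethyl) lactone, new group trans to the C7 side chain | C[C@H](O[Si](C)(C)C(C)(C)C)/C(C)=C\[C@H](O[Si](C(C)C)(C(C)C)C(C)C)[C@@H]1[C@@H](CN(C)C)C(=O)O[C@H]1C[C@@]1(C)COC(C)(C)O1 | intermediate
25 | trimethylammonium iodide of 24 | C[C@H](O[Si](C)(C)C(C)(C)C)/C(C)=C\[C@H](O[Si](C(C)C)(C(C)C)C(C)C)[C@@H]1[C@@H](C[N+](C)(C)C)C(=O)O[C@H]1C[C@@]1(C)COC(C)(C)O1.[I-] | intermediate
26 | α-methylene γ-lactone, 6-OTIPS, 3-OTBS, C1/C10 acetonide | C[C@H](O[Si](C)(C)C(C)(C)C)/C(C)=C\[C@H](O[Si](C(C)C)(C(C)C)C(C)C)[C@@H]1C(=C)C(=O)O[C@H]1C[C@@]1(C)COC(C)(C)O1 | intermediate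
27 | triol: C1 primary OH, C10 tertiary OH (S), C3 allylic OH; 6-OTIPS; α-methylene lactone | C[C@H](O)/C(C)=C\[C@H](O[Si](C(C)C)(C(C)C)C(C)C)[C@@H]1C(=C)C(=O)O[C@H]1C[C@](C)(O)CO | intermediate
28 | keto aldehyde: C1 aldehyde, C10 tertiary OH (S), C3 methyl ketone | CC(=O)/C(C)=C\[C@H](O[Si](C(C)C)(C(C)C)C(C)C)[C@@H]1C(=C)C(=O)O[C@H]1C[C@](C)(O)C=O | intermediate
29 | α-hydroxy acid (C1 carboxylic acid, (10S)-hydroxyl) | CC(=O)/C(C)=C\[C@H](O[Si](C(C)C)(C(C)C)C(C)C)[C@@H]1C(=C)C(=O)O[C@H]1C[C@](C)(O)C(=O)O | intermediate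
30 | pentafluorophenyl ester of 29 | CC(=O)/C(C)=C\[C@H](O[Si](C(C)C)(C(C)C)C(C)C)[C@@H]1C(=C)C(=O)O[C@H]1C[C@](C)(O)C(=O)Oc1c(F)c(F)c(F)c(F)c1F | intermediate
31 | (10S)-mesylate of 30 (key-step precursor) | CC(=O)/C(C)=C\[C@H](O[Si](C(C)C)(C(C)C)C(C)C)[C@@H]1C(=C)C(=O)O[C@H]1C[C@](C)(OS(C)(=O)=O)C(=O)Oc1c(F)c(F)c(F)c(F)c1F | intermediate
32 | macrocyclic 1,3-diketone (10S)-mesylate (10-membered carbocycle; formed as its magnesium enolate) | C=C1C(=O)O[C@H]2C[C@](C)(OS(C)(=O)=O)C(=O)CC(=O)/C(C)=C\[C@H](O[Si](C(C)C)(C(C)C)C(C)C)[C@H]12 | intermediate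
33 | 6-O-triisopropylsilyl 1-oxo-3,10-epoxygermacra-2,4(Z),11(13)-trien-12,8-olide, (6S,7R,8S,10R) | C=C1C(=O)O[C@H]2C[C@@]3(C)OC(=CC3=O)/C(C)=C\[C@H](O[Si](C(C)C)(C(C)C)C(C)C)[C@H]12 | intermediate
34 | 6-hydroxy-1-oxo-3,10-epoxygermacra-2,4(Z),11(13)-trien-12,8-olide (configuration as in the target) | C=C1C(=O)O[C@H]2C[C@@]3(C)OC(=CC3=O)/C(C)=C\[C@H](O)[C@H]12 | intermediate
35 | methyl angelate, methyl (2Z)-2-methylbut-2-enoate | C/C=C(C)\C(=O)OC | starting material
36 | (2Z)-2-methylbut-2-en-1-ol | C/C=C(C)\CO | intermediate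
37 | [(2S,3R)-2,3-dimethyloxiran-2-yl]methanol | OC[C@]1(C)O[C@@H]1C | intermediate
38 | (2R,3R)-2,3-dimethyloxirane-2-carboxylic acid | OC(=O)[C@]1(C)O[C@@H]1C | intermediate
39 | mixed anhydride of 38 with 2,4,6-trichlorobenzoic acid | O=C(OC(=O)[C@]1(C)O[C@@H]1C)c1c(Cl)cc(Cl)cc1Cl | intermediate
40 | CNP0258430.3: (6S,7R,8S,10R)-6-[(2R,3R)-2,3-dimethyloxirane-2-carbonyloxy]-1-oxo-3,10-epoxygermacra-2,4(Z),11(13)-trien-12,8-olide | C=C1C(=O)O[C@H]2C[C@@]3(C)OC(=CC3=O)/C(C)=C\[C@H](OC(=O)[C@]3(C)O[C@@H]3C)[C@H]12 | target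

**Count**
Total steps: 24. Longest linear sequence: 18 (steps 1–3, 7–20 and 24).

**Steps most likely to fail**

Step 19 (proposed new method). The ring closure may lose to O-acylation or to oligomerization, and the configuration at C10 may leak through bromide exchange or ionization of the mesylate before the oxygen attacks. The fallback makes the two bonds one after the other by known reactions. It sets out from keto aldehyde 28. Mesylation of the tertiary hydroxyl (MsCl, Et3N) gives mesyloxy keto aldehyde F1. The dibutylboron enolate of its methyl ketone (Bu2BOTf, i-Pr2NEt, CH2Cl2, 1 mM, −78 °C, non-oxidative work-up) adds to the non-enolizable aldehyde in an intramolecular aldol reaction and closes the carbocycle as macrocyclic β-hydroxy ketone F2 (either C1 epimer serves). Dess–Martin oxidation then gives diketone 32, where the fallback comes back to the route; 32 is isolated and closed to 33 with K2CO3 in acetone.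

Step 18. The tertiary sulfonate may eliminate to the unsaturated ester, or the activated ester may be attacked while the hindered hydroxyl is slowly sulfonylated. The fallback reverses the order of activation. It sets out from hydroxy acid 29. Excess MsCl with Et3N at −30 °C sulfonylates both the tertiary hydroxyl and the carboxyl to the mixed carboxylic methanesulfonic anhydride F3. Pentafluorophenol opens F3 at the acyl carbon in the same flask, and the fallback comes back at 31.

Step 13. Aminomethylation of the hindered lactone enolate may stay incomplete, or the new double bond may drift into the ring during the elimination. The fallback replaces the Mannich/Hofmann sequence by aldol addition and dehydration. It sets out from lactone 22. LiN(i-Pr)2 and gaseous formaldehyde give hydroxymethyl lactone F4, MsCl with Et3N gives its mesylate F5, and DBU eliminates F5, so the fallback comes back at 26.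

**Further compounds**
F1 | step 19 | mesyloxy keto aldehyde: (10S)-mesylate of 28 | CC(=O)/C(C)=C\[C@H](O[Si](C(C)C)(C(C)C)C(C)C)[C@@H]1C(=C)C(=O)O[C@H]1C[C@](C)(OS(C)(=O)=O)C=O
F2 | step 19 | macrocyclic β-hydroxy ketone: C1 carbinol (either epimer), C3 ketone, (10S)-mesylate | C=C1C(=O)O[C@H]2C[C@](C)(OS(C)(=O)=O)C(O)CC(=O)/C(C)=C\[C@H](O[Si](C(C)C)(C(C)C)C(C)C)[C@H]12
F3 | step 18 | mixed carboxylic methanesulfonic anhydride of the (10S)-mesyloxy acid | CC(=O)/C(C)=C\[C@H](O[Si](C(C)C)(C(C)C)C(C)C)[C@@H]1C(=C)C(=O)O[C@H]1C[C@](C)(OS(C)(=O)=O)C(=O)OS(C)(=O)=O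
F4 | step 13 | 11-(hydroxymethyl) lactone from 22, new group trans to the C7 side chain | C[C@H](O[Si](C)(C)C(C)(C)C)/C(C)=C\[C@H](O[Si](C(C)C)(C(C)C)C(C)C)[C@@H]1[C@@H](CO)C(=O)O[C@H]1C[C@@]1(C)COC(C)(C)O1
F5 | step 13 | mesylate of F4 | C[C@H](O[Si](C)(C)C(C)(C)C)/C(C)=C\[C@H](O[Si](C(C)C)(C(C)C)C(C)C)[C@@H]1[C@@H](COS(C)(=O)=O)C(=O)O[C@H]1C[C@@]1(C)COC(C)(C)O1
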